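## Retrosynthetic overview

1. 15-Keto-PGF2α ⇒ the 13E-enone is kept latent until the last step as a saturated C13 phenylsulfone with C15 as a dioxolane (acid unmasking, then E1cB loss of sulfinate).
2. C5=C6 (Z) ⇒ Wittig reaction of a bicyclic lactol with the C1–C5 ylide; lactol ⇒ ozonolysis of an 8α-allyl group next to the 9α-OH (possible because no other C=C bond exists yet).
3. C9–OH ⇒ β-face hydride reduction of the cyclopentanone.
4. Key disconnection C12–C13 (plus C8–C7 in the same flask): α-lithiated 2-pentyl-2-[2-(phenylsulfonyl)ethyl]-1,3-dioxolane, a polarity-reversed homoenolate (β-acylvinyl anion) equivalent of oct-1-en-3-one, adds to (R)-4-silyloxycyclopent-2-enone and the enolate is trapped with allyl iodide.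
5. Ring order: the cyclopentane is bought intact and never built; only two temporary rings are made, the dioxolane (step 2) and then the lactol (step 5), and they are opened again in steps 7 and 6.

Assumption: all purchased materials, including the silyl-protected (R)-4-hydroxycyclopentenone building block, are taken to be available in bulk at low cost; prostaglandin numbering (C1 to C20) is used for positions.

## Route

Step 1
Reactants: 1 oct-1-en-3-one; 2 sodium benzenesulfinate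
Product: 3 1-(phenylsulfonyl)octan-3-one
Conditions: PhSO2Na (1.2 equiv), AcOH (1.5 equiv), EtOH/H2O, rt, 12 h
Reagents that add atoms: none
Why: Sulfa-Michael (conjugate) addition, in which the soft sulfinate sulfur adds to the β-carbon of the vinyl ketone and AcOH protonates the enolate, installs the sulfonyl handle at the future C13 without creating a stereocenter.

Step 2
Reactants: 3 1-(phenylsulfonyl)octan-3-one; 4 ethylene glycol
Product: 5 2-pentyl-2-[2-(phenylsulfonyl)ethyl]-1,3-dioxolane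
Conditions: TsOH·H2O (5 mol %), toluene, reflux, Dean–Stark
Reagents that add atoms: none
Why: Acid-catalysed ketalisation with azeotropic removal of water masks the C15 ketone, so the sulfone can be lithiated and carried through basic steps without retro-Michael loss of sulfinate, and no stereocenter is formed.

Step 3
Reactants: 5 2-pentyl-2-[2-(phenylsulfonyl)ethyl]-1,3-dioxolane; 6 (R)-4-[(tert-butyldimethylsilyl)oxy]cyclopent-2-en-1-one; 7 allyl iodide
Product: 10 (2R,3R,4R)-4-[(tert-butyldimethylsilyl)oxy]-3-[(1RS)-2-(2-pentyl-1,3-dioxolan-2-yl)-1-(phenylsulfonyl)ethyl]-2-(prop-2-en-1-yl)cyclopentan-1-one, via lithiated sulfone 8 (not isolated), via lithium enolate 9 (not isolated)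
Conditions: 5 (1.15 equiv), n-BuLi (1.1 equiv), THF, −78 °C, 30 min; HMPA (4 equiv); 6 (1.0 equiv), −78 °C, 1 h; 7 (4 equiv), −78 → −30 °C, 3 h; aq NH4Cl
Reagents that add atoms: none
Why: Tandem Michael addition–enolate alkylation (three-component coupling), in which the sulfone-stabilised carbanion 8, a homoenolate (β-acylvinyl anion) equivalent of oct-1-en-3-one, adds 1,4 in THF–HMPA to the enone β-carbon anti to the C11 silyloxy group, so that two enone β-carbons (C12 and C13, normally both electrophilic) are joined, and the regiodefined lithium enolate 9 is then allylated anti to the new C12 substituent to give the 8α,12β-trans arrangement, while C13 forms as an epimer mixture that is erased in step 7.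

Step 4
Reactants: 10 (2R,3R,4R)-4-[(tert-butyldimethylsilyl)oxy]-3-[(1RS)-2-(2-pentyl-1,3-dioxolan-2-yl)-1-(phenylsulfonyl)ethyl]-2-(prop-2-en-1-yl)cyclopentan-1-one
Product: 11 (1S,2R,3R,4R)-4-[(tert-butyldimethylsilyl)oxy]-3-[(1RS)-2-(2-pentyl-1,3-dioxolan-2-yl)-1-(phenylsulfonyl)ethyl]-2-(prop-2-en-1-yl)cyclopentan-1-ol
Conditions: LiBH(s-Bu)3 (1.3 equiv), THF, −78 °C, 1 h; then H2O
Reagents that add atoms: none
Why: Diastereoselective ketone reduction, in which the bulky tri-sec-butylborohydride attacks the C9 carbonyl from the β-face, away from the adjacent α-allyl group and the α-silyloxy group, gives the 9α-alcohol cis to the allyl group, as in reductions of PGE-type ketones to PGF-type alcohols.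

Step 5
Reactants: 11 (1S,2R,3R,4R)-4-[(tert-butyldimethylsilyl)oxy]-3-[(1RS)-2-(2-pentyl-1,3-dioxolan-2-yl)-1-(phenylsulfonyl)ethyl]-2-(prop-2-en-1-yl)cyclopentan-1-ol
Product: 14 (3aR,4R,5R,6aS)-5-[(tert-butyldimethylsilyl)oxy]-4-[(1RS)-2-(2-pentyl-1,3-dioxolan-2-yl)-1-(phenylsulfonyl)ethyl]hexahydro-2H-cyclopenta[b]furan-2-ol (anomer mixture), via ozonide 12 (not isolated), via hydroxy aldehyde 13 (not isolated)
Conditions: O3, CH2Cl2, −78 °C; then PPh3 (1.5 equiv), −78 °C → rt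
Reagents that add atoms: ozone, [O-][O+]=O
Why: Ozonolysis with reductive work-up cleaves the only C=C bond present (C13=C14 is still latent as the saturated sulfone) and the C6 aldehyde is trapped by the cis 9α-hydroxyl as the five-membered lactol, with no change at the existing stereocenters.

Step 6
Reactants: 14 (3aR,4R,5R,6aS)-5-[(tert-butyldimethylsilyl)oxy]-4-[(1RS)-2-(2-pentyl-1,3-dioxolan-2-yl)-1-(phenylsulfonyl)ethyl]hexahydro-2H-cyclopenta[b]furan-2-ol; 15 (4-carboxybutyl)triphenylphosphonium bromide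
Product: 17 (Z)-7-[(1R,2R,3R,5S)-3-[(tert-butyldimethylsilyl)oxy]-5-hydroxy-2-[(1RS)-2-(2-pentyl-1,3-dioxolan-2-yl)-1-(phenylsulfonyl)ethyl]cyclopentyl]hept-5-enoic acid, via phosphonium ylide 16 (not isolated)
Conditions: 15 (5 equiv), KOtBu (9.8 equiv), THF, 0 °C → rt; then 14, 0 °C → rt, 3 h; aq NaH2PO4 (pH 5)
Reagents that add atoms: none
Why: Wittig olefination of the lactol through its open hydroxy-aldehyde form with the non-stabilised ylide gives the (5Z)-alkene under kinetic control, as in the classical prostaglandin end-game, and the ketal, the sulfone (which has no β-leaving group while C15 is masked) and the silyl ether survive the base.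

Step 7
Reactants: 17 (Z)-7-[(1R,2R,3R,5S)-3-[(tert-butyldimethylsilyl)oxy]-5-hydroxy-2-[(1RS)-2-(2-pentyl-1,3-dioxolan-2-yl)-1-(phenylsulfonyl)ethyl]cyclopentyl]hept-5-enoic acid
Product: 19 15-keto-PGF2α [(Z)-7-[(1R,2R,3R,5S)-3,5-dihydroxy-2-[(E)-3-oxooct-1-en-1-yl]cyclopentyl]hept-5-enoic acid], via sulfonyl ketone 18 (not isolated)
Conditions: 1 M aq HCl/THF (1:2), rt, 16 h; extract, concentrate; then DBU (3 equiv), CH2Cl2, 0 °C → rt, 1 h; pH 4 buffer wash
Reagents that add atoms: water, O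
Why: Acidic hydrolysis removes the silyl ether and the dioxolane, and the liberated β-sulfonyl ketone then loses benzenesulfinate by DBU-mediated E1cB elimination to give the thermodynamically favoured, conjugated (13E)-enone without touching the ring stereocenters.

## Compound list

1 | oct-1-en-3-one | C=CC(=O)CCCCC | starting material
2 | sodium benzenesulfinate | [Na+].[O-]S(=O)c1ccccc1 | starting material
3 | 1-(phenylsulfonyl)octan-3-one | CCCCCC(=O)CCS(=O)(=O)c1ccccc1 | intermediate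
4 | ethylene glycol (ethane-1,2-diol) | OCCO | starting material
5 | 2-pentyl-2-[2-(phenylsulfonyl)ethyl]-1,3-dioxolane | CCCCCC1(CCS(=O)(=O)c2ccccc2)OCCO1 | intermediate
6 | (R)-4-[(tert-butyldimethylsilyl)oxy]cyclopent-2-en-1-one | C1=CC(=O)C[C@H]1O[Si](C)(C)C(C)(C)C | starting material
7 | allyl iodide (3-iodoprop-1-ene) | C=CCI | starting material
8 | [2-(2-pentyl-1,3-dioxolan-2-yl)-1-(phenylsulfonyl)ethyl]lithium | CCCCCC1(OCCO1)CC([Li])S(=O)(=O)c1ccccc1 | intermediate
9 | lithium (3R,4R)-4-[(tert-butyldimethylsilyl)oxy]-3-[(1RS)-2-(2-pentyl-1,3-dioxolan-2-yl)-1-(phenylsulfonyl)ethyl]cyclopent-1-en-1-olate | CCCCCC2(OCCO2)CC(S(=O)(=O)c2ccccc2)[C@@H]1C=C(O[Li])C[C@H]1O[Si](C)(C)C(C)(C)C | intermediate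
10 | (2R,3R,4R)-4-[(tert-butyldimethylsilyl)oxy]-3-[(1RS)-2-(2-pentyl-1,3-dioxolan-2-yl)-1-(phenylsulfonyl)ethyl]-2-(prop-2-en-1-yl)cyclopentan-1-one (8α-allyl, 12β-side chain, 11α-OTBS; C13 epimers) | CCCCCC2(OCCO2)CC(S(=O)(=O)c2ccccc2)[C@@H]1[C@@H](CC=C)C(=O)C[C@H]1O[Si](C)(C)C(C)(C)C | intermediate
11 | (1S,2R,3R,4R)-4-[(tert-butyldimethylsilyl)oxy]-3-[(1RS)-2-(2-pentyl-1,3-dioxolan-2-yl)-1-(phenylsulfonyl)ethyl]-2-(prop-2-en-1-yl)cyclopentan-1-ol (9α-OH) | CCCCCC2(OCCO2)CC(S(=O)(=O)c2ccccc2)[C@@H]1[C@@H](CC=C)[C@@H](O)C[C@H]1O[Si](C)(C)C(C)(C)C | intermediate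
12 | (1S,2R,3R,4R)-4-[(tert-butyldimethylsilyl)oxy]-3-[(1RS)-2-(2-pentyl-1,3-dioxolan-2-yl)-1-(phenylsulfonyl)ethyl]-2-[(1,2,4-trioxolan-3-yl)methyl]cyclopentan-1-ol (ozonide) | CCCCCC2(OCCO2)CC(S(=O)(=O)c2ccccc2)[C@@H]1[C@@H](CC3OCOO3)[C@@H](O)C[C@H]1O[Si](C)(C)C(C)(C)C | intermediate
13 | 2-[(1R,2R,3R,5S)-3-[(tert-butyldimethylsilyl)oxy]-5-hydroxy-2-[(1RS)-2-(2-pentyl-1,3-dioxolan-2-yl)-1-(phenylsulfonyl)ethyl]cyclopentyl]acetaldehyde | CCCCCC2(OCCO2)CC(S(=O)(=O)c2ccccc2)[C@@H]1[C@@H](CC=O)[C@@H](O)C[C@H]1O[Si](C)(C)C(C)(C)C | intermediate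
14 | (3aR,4R,5R,6aS)-5-[(tert-butyldimethylsilyl)oxy]-4-[(1RS)-2-(2-pentyl-1,3-dioxolan-2-yl)-1-(phenylsulfonyl)ethyl]hexahydro-2H-cyclopenta[b]furan-2-ol (cis-fused lactol, anomer mixture) | CCCCCC2(OCCO2)CC(S(=O)(=O)c2ccccc2)[C@@H]1[C@H]3CC(O)O[C@H]3C[C@H]1O[Si](C)(C)C(C)(C)C | intermediate
15 | (4-carboxybutyl)triphenylphosphonium bromide | OC(=O)CCCC[P+](c1ccccc1)(c1ccccc1)c1ccccc1.[Br-] | starting material
16 | potassium 5-(triphenylphosphoranylidene)pentanoate | [K+].[O-]C(=O)CCCC=P(c1ccccc1)(c1ccccc1)c1ccccc1 | intermediate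
17 | (Z)-7-[(1R,2R,3R,5S)-3-[(tert-butyldimethylsilyl)oxy]-5-hydroxy-2-[(1RS)-2-(2-pentyl-1,3-dioxolan-2-yl)-1-(phenylsulfonyl)ethyl]cyclopentyl]hept-5-enoic acid | CCCCCC2(OCCO2)CC(S(=O)(=O)c2ccccc2)[C@@H]1[C@@H](C/C=C\CCCC(=O)O)[C@@H](O)C[C@H]1O[Si](C)(C)C(C)(C)C | intermediate
18 | (Z)-7-[(1R,2R,3R,5S)-3,5-dihydroxy-2-[(1RS)-3-oxo-1-(phenylsulfonyl)octyl]cyclopentyl]hept-5-enoic acid | CCCCCC(=O)CC(S(=O)(=O)c2ccccc2)[C@@H]1[C@@H](C/C=C\CCCC(=O)O)[C@@H](O)C[C@H]1O | intermediate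
19 | 15-keto-PGF2α, (Z)-7-[(1R,2R,3R,5S)-3,5-dihydroxy-2-[(E)-3-oxooct-1-en-1-yl]cyclopentyl]hept-5-enoic acid | CCCCCC(=O)/C=C/[C@@H]1[C@@H](C/C=C\CCCC(=O)O)[C@@H](O)C[C@H]1O | target

## Step count and risks

Total step count: 7. Longest linear sequence: 7 steps (1 → 19); compounds 6, 7 and 15 enter as purchased materials.

The three steps most likely to fail are steps 3, 4 and 7.

Step 3 carries the most risk: the lithiated sulfone may add 1,2, may deprotonate the base-sensitive silyloxy enone, or the enolate may exchange protons before it is allylated. The fallback puts the allyl group on the ring first and turns the coupling into a two-component conjugate addition. It sets out from 6: iodination (I2, pyridine, CH2Cl2, 0 °C) gives (R)-4-[(tert-butyldimethylsilyl)oxy]-2-iodocyclopent-2-en-1-one F1. Stille coupling with allyltributylstannane (Pd(PPh3)4, CuI, DMF, rt) gives (R)-4-[(tert-butyldimethylsilyl)oxy]-2-(prop-2-en-1-yl)cyclopent-2-en-1-one F2. Addition of the lithiated sulfone 8 to F2 (THF/HMPA, −78 °C) and protonation, which leads to the thermodynamically preferred 8,12-trans isomer, comes back to the route at 10.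

Step 4 may give poor C9 selectivity, because the branched C13 substituent on the β-face is bulkier than the vinyl group of the PGE precedents. The fallback replaces direct stereocontrol by inversion. It sets out from 10: NaBH4 in MeOH at −20 °C gives both C9 epimers, from which (1R,2R,3R,4R)-4-[(tert-butyldimethylsilyl)oxy]-3-[(1RS)-2-(2-pentyl-1,3-dioxolan-2-yl)-1-(phenylsulfonyl)ethyl]-2-(prop-2-en-1-yl)cyclopentan-1-ol F3 (the 9β-alcohol) is separated. Mitsunobu esterification (4-nitrobenzoic acid, PPh3, DIAD, THF) inverts C9 to (1S,2R,3R,4R)-4-[(tert-butyldimethylsilyl)oxy]-3-[(1RS)-2-(2-pentyl-1,3-dioxolan-2-yl)-1-(phenylsulfonyl)ethyl]-2-(prop-2-en-1-yl)cyclopentyl 4-nitrobenzoate F4. Methanolysis (K2CO3, MeOH, rt) comes back to the route at 11.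

Step 7 may fail because the free diol enone is exposed to DBU, which could cause γ-deprotonation at C12 or loss of the C11 hydroxyl. The fallback changes the order of unmasking so that the final product is released under acidic fluoride conditions and never meets base. It sets out from 17: PPTS in wet acetone at 50 °C removes only the dioxolane and gives (Z)-7-[(1R,2R,3R,5S)-3-[(tert-butyldimethylsilyl)oxy]-5-hydroxy-2-[(1RS)-3-oxo-1-(phenylsulfonyl)octyl]cyclopentyl]hept-5-enoic acid F5. DBU in CH2Cl2 at 0 °C then eliminates sulfinate while C11 is still silylated and gives (Z)-7-[(1R,2R,3R,5S)-3-[(tert-butyldimethylsilyl)oxy]-5-hydroxy-2-[(E)-3-oxooct-1-en-1-yl]cyclopentyl]hept-5-enoic acid F6. HF·pyridine in MeCN at 0 °C removes the silyl group and comes back to the route at 19.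

## Further compounds

F1 | step 3 | (R)-4-[(tert-butyldimethylsilyl)oxy]-2-iodocyclopent-2-en-1-one | C1=C(I)C(=O)C[C@H]1O[Si](C)(C)C(C)(C)C
F2 | step 3 | (R)-4-[(tert-butyldimethylsilyl)oxy]-2-(prop-2-en-1-yl)cyclopent-2-en-1-one | C1=C(CC=C)C(=O)C[C@H]1O[Si](C)(C)C(C)(C)C
F3 | step 4 | (1R,2R,3R,4R)-4-[(tert-butyldimethylsilyl)oxy]-3-[(1RS)-2-(2-pentyl-1,3-dioxolan-2-yl)-1-(phenylsulfonyl)ethyl]-2-(prop-2-en-1-yl)cyclopentan-1-ol | CCCCCC2(OCCO2)CC(S(=O)(=O)c2ccccc2)[C@@H]1[C@@H](CC=C)[C@H](O)C[C@H]1O[Si](C)(C)C(C)(C)C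
F4 | step 4 | (1S,2R,3R,4R)-4-[(tert-butyldimethylsilyl)oxy]-3-[(1RS)-2-(2-pentyl-1,3-dioxolan-2-yl)-1-(phenylsulfonyl)ethyl]-2-(prop-2-en-1-yl)cyclopentyl 4-nitrobenzoate | CCCCCC2(OCCO2)CC(S(=O)(=O)c2ccccc2)[C@@H]1[C@@H](CC=C)[C@@H](OC(=O)c2ccc(cc2)[N+](=O)[O-])C[C@H]1O[Si](C)(C)C(C)(C)C
F5 | step 7 | (Z)-7-[(1R,2R,3R,5S)-3-[(tert-butyldimethylsilyl)oxy]-5-hydroxy-2-[(1RS)-3-oxo-1-(phenylsulfonyl)octyl]cyclopentyl]hept-5-enoic acid | CCCCCC(=O)CC(S(=O)(=O)c2ccccc2)[C@@H]1[C@@H](C/C=C\CCCC(=O)O)[C@@H](O)C[C@H]1O[Si](C)(C)C(C)(C)C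
F6 | step 7 | (Z)-7-[(1R,2R,3R,5S)-3-[(tert-butyldimethylsilyl)oxy]-5-hydroxy-2-[(E)-3-oxooct-1-en-1-yl]cyclopentyl]hept-5-enoic acid | CCCCCC(=O)/C=C/[C@@H]1[C@@H](C/C=C\CCCC(=O)O)[C@@H](O)C[C@H]1O[Si](C)(C)C(C)(C)C
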